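**Strategy.** The dihydropyranone ring (O1, C2, C3, C4, C4a, C8a) is read as (S)-β-butyrolactone whose acyl C4–O1 bond has been split by the C4a=C8a edge of the carbocycle. The precursor of the key step is therefore a fully substituted aryllithium with lithium at C4a and fluorine at C8a, flanked by the C8 methyl. In one operation it is acylated at the lactone carbonyl and the released C2 alkoxide displaces fluoride: a two-atom ring expansion (oxetanone to pyranone) that joins both fragments, carries C2 in unchanged from the chiral pool and fixes O1 next to C8. Deprotection and a ligand-controlled Pd allylic dearomatisation at C8 then set the geranyl/methyl quaternary centre.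

Key step: step 4

Remark: atom labels follow chromanone numbering of the target (O1, C2 = CHMe, C4 = ring ketone, C5 = C–OH, C6 = prenyl carbon, C7 = C=O, C8 = quaternary carbon); the target is treated as its drawn, chelated 5-hydroxy-4,7-dione tautomer, (2S,8R).
Remark: the sense of induction of the Trost ligand in step 7 cannot be predicted with certainty; the (S,S) ligand is written and its antipode is used if a pilot run shows 8S.

Step 1
Reactants: 1 5-fluorobenzene-1,3-diol (5-fluororesorcinol)
Product: 2 1-fluoro-3,5-bis(methoxymethoxy)benzene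
Conditions: NaH, MOMCl, DMF, 0 → 23 °C
Reagents that add atoms: chloromethyl methyl ether, COCCl
Why: Double Williamson etherification of the two phenoxides (SN2 at the chloromethyl carbon) installs acid-labile groups that also serve as ortho-directing groups for the three metalations that follow.

Step 2
Reactants: 2 1-fluoro-3,5-bis(methoxymethoxy)benzene
Product: 4 5-fluoro-1,3-bis(methoxymethoxy)-2-(3-methylbut-2-en-1-yl)benzene, via aryllithium 3 (not isolated)
Conditions: n-BuLi, THF, 0 °C; CuBr·SMe2 (10 mol %), prenyl bromide, −78 → 0 °C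
Reagents that add atoms: prenyl bromide (1-bromo-3-methylbut-2-ene), CC(C)=CCBr
Why: Directed ortho-metalation should occur between the two chelating OMOM groups (coordination control, not next to fluorine), and copper-catalysed SN2 allylation at the primary carbon of prenyl bromide places the prenyl group on the future C6.

Step 3
Reactants: 4 5-fluoro-1,3-bis(methoxymethoxy)-2-(3-methylbut-2-en-1-yl)benzene
Product: 6 1-fluoro-3,5-bis(methoxymethoxy)-2-methyl-4-(3-methylbut-2-en-1-yl)benzene, via aryllithium 5 (not isolated)
Conditions: n-BuLi, THF, −78 °C; MeI, −78 → 0 °C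
Reagents that add atoms: iodomethane, CI
Why: The two remaining ring hydrogens are equivalent and each lies between fluorine and OMOM, so a second directed ortho-metalation at −78 °C (cold enough to prevent LiF loss to an aryne) and SN2 methylation should give one product with methyl on the future C8.

Step 4
Reactants: 6 1-fluoro-3,5-bis(methoxymethoxy)-2-methyl-4-(3-methylbut-2-en-1-yl)benzene; 7 (4S)-4-methyloxetan-2-one [(S)-β-butyrolactone]
Product: 10 (2S)-5,7-bis(methoxymethoxy)-2,8-dimethyl-6-(3-methylbut-2-en-1-yl)-2,3-dihydro-4H-chromen-4-one, via aryllithium 8 (not isolated), via lithium alkoxide 9 (not isolated)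
Conditions: s-BuLi, THF, −78 °C; 7 (1.3 equiv), −78 °C; then DMPU, −78 → 23 °C
Reagents that add atoms: none
Why: Proposed new method: a two-atom ring expansion of a β-lactone by an ortho-fluoroaryllithium, reasoned as acyl–oxygen cleavage followed by oxa-SNAr: the hard aryllithium 8 adds to the strained lactone carbonyl, the tetrahedral intermediate collapses with C4–O1 scission to the ketone alkoxide 9, and on warming the alkoxide adds at C8a (anion stabilised through C4a into the new C4 ketone) and expels fluoride. The closest known reaction types are the acyl-selective opening of β-lactones by organolithium reagents to β-hydroxy ketones, the oxa-SNAr closure of 2-fluoroaryl ketones to chromanones and chromones, and formal aryne σ-insertion into acyl–heteroatom bonds (8 is an aryne equivalent). The pyranone ring closes by a 6-endo-trig conjugate addition at C8a of the C8a=C4a–C4=O unit followed by fluoride loss (addition–elimination). No new stereocentre is formed: C2 comes from (S)-7 and none of its bonds is broken, so the S configuration is retained. The step needs acyl rather than alkyl attack on the lactone (hard lithium reagent, −78 °C), mono-addition (the di-ortho-substituted ketone of 9 is twisted and hindered) and ring closure faster than retro-aldol of 9 (DMPU, low temperature); the 8-methyl/6-prenyl regiochemistry is not at stake because fluorine is the only leaving group and sits between C4a and the methyl-bearing C8.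

Step 5
Reactants: 10 (2S)-5,7-bis(methoxymethoxy)-2,8-dimethyl-6-(3-methylbut-2-en-1-yl)-2,3-dihydro-4H-chromen-4-one
Product: 11 (2S)-5,7-dihydroxy-2,8-dimethyl-6-(3-methylbut-2-en-1-yl)-2,3-dihydro-4H-chromen-4-one
Conditions: 3 M HCl, MeOH, 40 °C
Reagents that add atoms: none
Why: Acid-catalysed methanolysis of the two MOM acetals (transacetalisation) should free both phenols, while C2 is safe because no base is present to open the ring by retro-oxa-Michael and dilute acid at this temperature should leave the prenyl group uncyclised.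

Step 6
Reactants: 12 geraniol [(2E)-3,7-dimethylocta-2,6-dien-1-ol]
Product: 13 (2E)-3,7-dimethylocta-2,6-dien-1-yl methyl carbonate (geranyl methyl carbonate)
Conditions: ClCO2Me, pyridine, CH2Cl2, 0 °C
Reagents that add atoms: methyl chloroformate, COC(=O)Cl
Why: Acylation of the primary allylic alcohol gives the carbonate needed for base-free ionisation by Pd(0) and does not touch the E alkene.

Step 7
Reactants: 11 (2S)-5,7-dihydroxy-2,8-dimethyl-6-(3-methylbut-2-en-1-yl)-2,3-dihydro-4H-chromen-4-one; 13 geranyl methyl carbonate
Product: 14 (2S,8R)-8-[(2E)-3,7-dimethylocta-2,6-dien-1-yl]-5-hydroxy-2,8-dimethyl-6-(3-methylbut-2-en-1-yl)-2,3-dihydro-4H-chromene-4,7(8H)-dione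
Conditions: Pd2(dba)3·CHCl3 (2.5 mol %), (S,S)-DACH-phenyl Trost ligand (7.5 mol %), THF, 0 → 23 °C
Reagents that add atoms: none
Why: Tsuji–Trost asymmetric allylic alkylation with dearomatisation: Pd(0) ionises 13 to a π-geranyl complex and methoxide, which forms the 7-phenoxide of 11; C-attack from C8 at the less hindered allyl terminus should give the linear E-geranyl group, any O-geranyl ether re-ionises and funnels to the irreversibly C-alkylated dienone, C8 is expected to win over C6 because it carries the smaller substituent and its alkylation keeps the 5-OH···O=C4 chelate, and the new C8 stereocentre (R) is set by the chiral ligand pocket selecting the face of the phenoxide, independently of the remote C2.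

**Compound list**

1 | 5-fluorobenzene-1,3-diol (5-fluororesorcinol) | Oc1cc(O)cc(F)c1 | starting material
2 | 1-fluoro-3,5-bis(methoxymethoxy)benzene | COCOc1cc(F)cc(OCOC)c1 | intermediate
3 | [4-fluoro-2,6-bis(methoxymethoxy)phenyl]lithium | [Li]c1c(OCOC)cc(F)cc1OCOC | intermediate
4 | 5-fluoro-1,3-bis(methoxymethoxy)-2-(3-methylbut-2-en-1-yl)benzene | COCOc1cc(F)cc(OCOC)c1CC=C(C)C | intermediate
5 | [2-fluoro-4,6-bis(methoxymethoxy)-5-(3-methylbut-2-en-1-yl)phenyl]lithium | [Li]c1c(F)cc(OCOC)c(CC=C(C)C)c1OCOC | intermediate
6 | 1-fluoro-3,5-bis(methoxymethoxy)-2-methyl-4-(3-methylbut-2-en-1-yl)benzene | Cc1c(F)cc(OCOC)c(CC=C(C)C)c1OCOC | intermediate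
7 | (4S)-4-methyloxetan-2-one [(S)-β-butyrolactone] | C[C@H]1CC(=O)O1 | starting material
8 | [2-fluoro-4,6-bis(methoxymethoxy)-3-methyl-5-(3-methylbut-2-en-1-yl)phenyl]lithium | [Li]c1c(F)c(C)c(OCOC)c(CC=C(C)C)c1OCOC | intermediate
9 | lithium (2S)-4-[2-fluoro-4,6-bis(methoxymethoxy)-3-methyl-5-(3-methylbut-2-en-1-yl)phenyl]-4-oxobutan-2-olate | C[C@H](O[Li])CC(=O)c1c(F)c(C)c(OCOC)c(CC=C(C)C)c1OCOC | intermediate
10 | (2S)-5,7-bis(methoxymethoxy)-2,8-dimethyl-6-(3-methylbut-2-en-1-yl)-2,3-dihydro-4H-chromen-4-one | C[C@H]1CC(=O)c2c(OCOC)c(CC=C(C)C)c(OCOC)c(C)c2O1 | intermediate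
11 | (2S)-5,7-dihydroxy-2,8-dimethyl-6-(3-methylbut-2-en-1-yl)-2,3-dihydro-4H-chromen-4-one | C[C@H]1CC(=O)c2c(O)c(CC=C(C)C)c(O)c(C)c2O1 | intermediate
12 | geraniol [(2E)-3,7-dimethylocta-2,6-dien-1-ol] | CC(C)=CCC/C(C)=C/CO | starting material
13 | (2E)-3,7-dimethylocta-2,6-dien-1-yl methyl carbonate | CC(C)=CCC/C(C)=C/COC(=O)OC | intermediate
14 | (2S,8R)-8-[(2E)-3,7-dimethylocta-2,6-dien-1-yl]-5-hydroxy-2,8-dimethyl-6-(3-methylbut-2-en-1-yl)-2,3-dihydro-4H-chromene-4,7(8H)-dione | CC(C)=CCC/C(C)=C/C[C@@]1(C)C(=O)C(CC=C(C)C)=C(O)C2=C1O[C@@H](C)CC2=O | target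

**Step count.** Total: 7 steps. Longest linear sequence: 6 steps (1, 2, 3, 4, 5, 7).

**Steps most likely to fail**

1. Step 4 (Proposed new method). What may go wrong: the hindered aryllithium may deprotonate the lactone or attack its alkyl–oxygen carbon instead of the carbonyl; 8 may lose LiF to an aryne if the temperature drifts; and alkoxide 9 may undergo retro-aldol on warming before the SNAr closes, eroding C2 and losing acetaldehyde. The fallback uses known chemistry, sets out from 6 and 7 and comes back at 10. Lactone 7 is opened with MeNH(OMe)·HCl/Me2AlCl to (3S)-3-hydroxy-N-methoxy-N-methylbutanamide F1, which is silylated (TBSCl, imidazole) to (3S)-3-[(tert-butyldimethylsilyl)oxy]-N-methoxy-N-methylbutanamide F2. Aryllithium 8, made from 6 as in step 4, is acylated by F2 at −78 °C (stable chelate, no over-addition) to the silyl-protected β-hydroxy ketone (3S)-3-[(tert-butyldimethylsilyl)oxy]-1-[2-fluoro-4,6-bis(methoxymethoxy)-3-methyl-5-(3-methylbut-2-en-1-yl)phenyl]butan-1-one F3. TBAF (catalytic, THF, 0 °C) then removes the silyl group and the alkoxide closes by oxa-SNAr to 10. The hydroxyl is masked while the C–C bond forms, so retro-aldol cannot intervene, and ring closure becomes a separate step.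

2. Step 7. What may go wrong: poor site selectivity between C8 and C6 or between carbon and oxygen, and poor facial selectivity at C8. The fallback goes from 11 directly to 14 by enantioselective alkylative dearomatisation under chiral ion-pair control: geranyl bromide, a cinchona-derived quaternary ammonium phase-transfer catalyst, Cs2CO3, toluene, −30 °C. This replaces the π-allyl pathway by SN2 attack of the catalyst-bound phenoxide on the bromide. Because C2 is fixed, the unwanted C8 epimer is a diastereomer of 14 and should be separable by chromatography. No new compound is made.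

3. Step 3 (the same lithiation recurs in step 4). What may go wrong: competing deprotonation at the benzylic–allylic CH2 of the prenyl group, or aryne formation from the ortho-fluoro aryllithium. The fallback sets out from 2 and comes back at 11, and keeps the prenyl group out of all organolithium chemistry. Aryllithium 3 is silylated (TMSCl) to [4-fluoro-2,6-bis(methoxymethoxy)phenyl]trimethylsilane F4. n-BuLi at −78 °C gives [2-fluoro-4,6-bis(methoxymethoxy)-5-(trimethylsilyl)phenyl]lithium F5, and MeI gives [4-fluoro-2,6-bis(methoxymethoxy)-3-methylphenyl]trimethylsilane F6. s-BuLi gives [2-fluoro-4,6-bis(methoxymethoxy)-3-methyl-5-(trimethylsilyl)phenyl]lithium F7, which with lactone 7 gives the lithium alkoxide F8 and then (2S)-5,7-bis(methoxymethoxy)-2,8-dimethyl-6-(trimethylsilyl)-2,3-dihydro-4H-chromen-4-one F9. HCl/MeOH removes both MOM groups and the activated aryl–silicon bond (ipso-protodesilylation) to give (2S)-5,7-dihydroxy-2,8-dimethyl-2,3-dihydro-4H-chromen-4-one F10. Friedel–Crafts prenylation at the only free position C6 (2-methylbut-3-en-2-ol, BF3·OEt2, dioxane) returns to 11.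

**Further compounds**

F1 | step 4 | (3S)-3-hydroxy-N-methoxy-N-methylbutanamide | C[C@H](O)CC(=O)N(C)OC
F2 | step 4 | (3S)-3-[(tert-butyldimethylsilyl)oxy]-N-methoxy-N-methylbutanamide | C[C@H](O[Si](C)(C)C(C)(C)C)CC(=O)N(C)OC
F3 | step 4 | (3S)-3-[(tert-butyldimethylsilyl)oxy]-1-[2-fluoro-4,6-bis(methoxymethoxy)-3-methyl-5-(3-methylbut-2-en-1-yl)phenyl]butan-1-one | C[C@H](O[Si](C)(C)C(C)(C)C)CC(=O)c1c(F)c(C)c(OCOC)c(CC=C(C)C)c1OCOC
F0 | step 7 | none | none
F4 | step 3 | [4-fluoro-2,6-bis(methoxymethoxy)phenyl]trimethylsilane | COCOc1cc(F)cc(OCOC)c1[Si](C)(C)C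
F5 | step 3 | [2-fluoro-4,6-bis(methoxymethoxy)-5-(trimethylsilyl)phenyl]lithium | [Li]c1c(F)cc(OCOC)c([Si](C)(C)C)c1OCOC
F6 | step 3 | [4-fluoro-2,6-bis(methoxymethoxy)-3-methylphenyl]trimethylsilane | Cc1c(F)cc(OCOC)c([Si](C)(C)C)c1OCOC
F7 | step 3 | [2-fluoro-4,6-bis(methoxymethoxy)-3-methyl-5-(trimethylsilyl)phenyl]lithium | [Li]c1c(F)c(C)c(OCOC)c([Si](C)(C)C)c1OCOC
F8 | step 3 | lithium (2S)-4-[2-fluoro-4,6-bis(methoxymethoxy)-3-methyl-5-(trimethylsilyl)phenyl]-4-oxobutan-2-olate | C[C@H](O[Li])CC(=O)c1c(F)c(C)c(OCOC)c([Si](C)(C)C)c1OCOC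
F9 | step 3 | (2S)-5,7-bis(methoxymethoxy)-2,8-dimethyl-6-(trimethylsilyl)-2,3-dihydro-4H-chromen-4-one | C[C@H]1CC(=O)c2c(OCOC)c([Si](C)(C)C)c(OCOC)c(C)c2O1
F10 | step 3 | (2S)-5,7-dihydroxy-2,8-dimethyl-2,3-dihydro-4H-chromen-4-one | C[C@H]1CC(=O)c2c(O)cc(O)c(C)c2O1
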